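**Bench unit.** An equivalent is the unit I count in on the amber flask. Its reach is 1.10: charged [partner] per charged [starting material]. If each starting material takes one partner, the limiting reagent changes hands at a reach of one. Above that line, starting material is the charge that can run out first, given time, and partner then keeps a spare share of 9.09% of its charge.

| setting | amber | flask |
|---|---|---|
| starting material | 0.80 M | 0.80 M |
| partner | 0.88 M | 0.880 M |
| precatalyst | 0.40 mM | 0.40 mM |
| remark | the very flask that is asked about, followed so far |  |
| time |  | 8.0 d |

amber run (percent of the starting material charged)

| time / h | target / % | starting material / % |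
|---|---|---|
| 12.0 | 2.5 | 97.6 |
| 20.0 | 6.3 | 89.7 |
| 30.0 | 13.8 | 82.8 |
| 40.0 | 21.9 | 70.5 |
| 72.0 | 51.9 | 30.5 |
| 96.0 | 70.6 | 6.2 |
| 144 | 76.9 | 0 |

(readings scatter by 1 percentage point)

- removed target is counted in
- additions bring no volume worth counting

- birch: at 8.0 d add partner, 50.0% of the amount charged, then wait 15 d
- elm: at 8.0 d take out 90% of the target then present, then wait 15 d
- larch: at 8.0 d add precatalyst, 50.0% of the amount charged, then wait 15 d
- ash: change nothing and wait 15 d more

- target, in percent of the starting material first charged, at 8.0 d
- the remedy with the largest gain of target, or "none" below 2 percentage points (birch / elm / larch / ash / none)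
- target present, with what was taken out counted in, in percent of the starting material first charged, after larch
- target present, with what was taken out counted in, in percent of the starting material first charged, after ash

**For you.** The amber flask stands on the starting-material side of the line, since its reach is above one. Starting material read 6.2% at 96.0 h and 0% at 144 h, against a scatter of 1 percentage point and a margin of 2 points. When you come at 8.0 d, I expect target near its last reading, 76.9%. Leave the flask alone: more partner raises a reach already above one, and I read no starting material to convert.

**The forecast.** It gives 77% now, 77% after larch, 77% after ash, and best none, because “The reaction is finished, not stalled”.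

**The result.** The amber flask gives 77.1% at 8.0 d, 77.1% after larch, 77.1% after ash, and best none.

    partner + free catalyst → catalyst intermediate A (k = 3.86 M⁻¹ s⁻¹)
    catalyst intermediate B ⇌ catalyst intermediate C (K = 0.379, k = 0.0468 s⁻¹)
    catalyst intermediate C → free catalyst + target (k = 0.0373 s⁻¹)
    partner + precatalyst → free catalyst + spent reagent (k = 1.11 × 10⁻⁵ M⁻¹ s⁻¹)
    starting material + catalyst intermediate A → catalyst intermediate B (k = 0.179 M⁻¹ s⁻¹)
    starting material + target → side product (k = 3.50 × 10⁻⁶ M⁻¹ s⁻¹)

**At rest.** Left ten times as long, to 1920 h, the amber flask still holds 77.1% target and 22.9% side product. Between 192 h and 1920 h, precatalyst goes from 5.35% to 0%, catalyst intermediate A from 94.6% to >99.9%, and spent reagent from 3.79 × 10⁻⁴ M to 4.00 × 10⁻⁴ M. At 192 h the amber flask holds starting material at 0% and partner at 19%, above the reckoned spare of 9.09%.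

**Leaner neighbour.** With [partner] at 0.22 M, the reach is 0.275, below one, so I expect partner to end that flask's run with starting material to spare. The neighbour flask shows partner at 0%, starting material at 56%, and target at 11.1%.

The readings were generated by integration on assumed constants; the scatter is artificial.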